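**Retrosynthetic overview**
1. Jezonodione ⇐ its hexamethyl ether; global O‑demethylation is the last step.
2. The bridged cyclohexenedione ring is closed last: C‑acetylation of a 2‑cinnamoyl‑3,4‑diarylcyclopentanone at its free α′‑CH2, then intramolecular aldol condensation (forms C1–C2 and C3=C4).
3. The C6 aryl ⇐ Rh‑catalysed conjugate addition of a 3,5‑dimethoxyphenylboronate to a 2‑acylcyclopent‑2‑enone, anti to the C7 aryl.
4. The cyclopentanone ring is formed second, by the key step: enantioselective, desymmetrising one‑carbon ring expansion (1,2‑shift) of a 3‑arylcyclobutanone with a styryl diazomethyl ketone. It sets C7, makes C5–C8 and C5–C6, and brings in C4 with the styryl arm.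
5. Pieces: veratrole (used twice, via 4‑bromoveratrole), 3‑oxocyclobutanecarboxylic acid (the first ring, bought), but‑3‑en‑2‑one, 1,3‑dimethoxybenzene, N‑methoxy‑N‑methylacetamide.

Assumption: the O‑methyl groups of veratrole and 1,3‑dimethoxybenzene are treated as phenol protecting groups; the α‑centres of the 2‑acylcyclopentanones are configurationally labile and are drawn as the epimer that reacts.

Target numbering used below: (1S,5R,6R,7R)‑bicyclo[3.2.1]oct‑3‑ene‑2,8‑dione, with the 3,5‑dihydroxyphenyl group at C6 (exo) and the 3,4‑dihydroxyphenyl group at C7 (endo).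

**Step 1**
Reactants: 1 veratrole (1,2‑dimethoxybenzene)
Product: 2 4‑bromo‑1,2‑dimethoxybenzene
Conditions: NBS (1.0 equiv), MeCN, 0 °C to rt
Reagents that add atoms: N‑bromosuccinimide, O=C1CCC(=O)N1Br
Why: Electrophilic aromatic bromination occurs para to a methoxy group of the symmetrical arene, giving one regioisomer.

**Step 2**
Reactants: 2 4‑bromo‑1,2‑dimethoxybenzene; 3 3‑oxocyclobutane‑1‑carboxylic acid
Product: 4 3‑(3,4‑dimethoxyphenyl)cyclobutan‑1‑one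
Conditions: Ir[dF(CF3)ppy]2(dtbbpy)PF6 (1 mol %), NiBr2·dme/dtbbpy (5 mol %), phthalimide (additive), Cs2CO3 (1.5 equiv), DMSO, blue LEDs, rt
Reagents that add atoms: none
Why: Ir/Ni metallaphotoredox decarboxylative C(sp3)–C(sp2) cross‑coupling: the carboxylate is oxidised to the 3‑oxocyclobutyl radical, which nickel couples with the aryl bromide; the product has a mirror plane, so no stereocentre arises.

**Step 3**
Reactants: 2 4‑bromo‑1,2‑dimethoxybenzene; 5 but‑3‑en‑2‑one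
Product: 6 (3E)‑4‑(3,4‑dimethoxyphenyl)but‑3‑en‑2‑one
Conditions: Pd(OAc)2 (2 mol %), P(o‑tol)3 (5 mol %), NaHCO3 (1.5 equiv), DMF, 100 °C
Reagents that add atoms: none
Why: Mizoroki–Heck arylation at the terminal carbon of the enone; syn‑insertion and syn‑β‑hydride elimination give the E‑alkene.

**Step 4**
Reactants: 6 (3E)‑4‑(3,4‑dimethoxyphenyl)but‑3‑en‑2‑one
Product: 8 (3E)‑1‑diazo‑4‑(3,4‑dimethoxyphenyl)but‑3‑en‑2‑one, via trifluoroacetyl diketone 7 (not isolated)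
Conditions: LiHMDS, THF, −78 °C; CF3CO2CH2CF3; 5% HCl work‑up; then MsN3, Et3N, H2O (1 equiv), MeCN, rt
Reagents that add atoms: methanesulfonyl azide, CS(=O)(=O)N=[N+]=[N-]
Why: Danheiser detrifluoroacetylative diazo transfer: trifluoroacetylation of the kinetic methyl enolate activates that carbon for N2 transfer from the sulfonyl azide, and the CF3CO group leaves as the N‑acylsulfonamide.

**Step 5**
Reactants: 4 3‑(3,4‑dimethoxyphenyl)cyclobutan‑1‑one; 8 (3E)‑1‑diazo‑4‑(3,4‑dimethoxyphenyl)but‑3‑en‑2‑one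
Product: 10 (4R)‑4‑(3,4‑dimethoxyphenyl)‑2‑[(2E)‑3‑(3,4‑dimethoxyphenyl)prop‑2‑enoyl]cyclopentan‑1‑one, via diazonium betaine 9 (not isolated)
Conditions: Sc(OTf)3 (10 mol %), chiral N,N′‑dioxide ligand (Feng type, 11 mol %; the enantiomer that gives 4R is chosen by screening), 4 Å MS, CH2Cl2, −20 °C, slow addition of 8
Reagents that add atoms: none
Why: Proposed new method: a chiral Sc(III)–N,N′‑dioxide complex binds the prochiral cyclobutanone and the diazo carbon of 8 adds anti to the aryl group with catalyst control of the configuration at the new diazonium carbon; in the chelated betaine 9 the N2+ group is then anti‑periplanar to only one of the two enantiotopic ring CH2 groups, and that CH2 makes the 1,2‑shift with loss of N2 (strain‑driven cyclobutanone→cyclopentanone ring expansion, Tiffeneau–Demjanov‑type diazo–carbonyl homologation), which sets C4 as R; the closest known reactions are Lewis‑acid‑catalysed ring expansions of cyclobutanones with diazo esters and catalytic asymmetric diazo homologations of cyclic ketones, not yet shown as a desymmetrisation with a terminal vinyl diazoketone.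

**Step 6**
Reactants: 10 (4R)‑4‑(3,4‑dimethoxyphenyl)‑2‑[(2E)‑3‑(3,4‑dimethoxyphenyl)prop‑2‑enoyl]cyclopentan‑1‑one
Product: 12 (4S)‑4‑(3,4‑dimethoxyphenyl)‑2‑[(2E)‑3‑(3,4‑dimethoxyphenyl)prop‑2‑enoyl]cyclopent‑2‑en‑1‑one, via α‑phenylselanyl diketone 11 (not isolated)
Conditions: PhSeCl, pyridine, CH2Cl2, 0 °C; then 30% H2O2, 0 °C to rt; product used at once
Reagents that add atoms: none
Why: Reich selenoxide route to a 2‑acylcycloalk‑2‑enone: the β‑diketone is selenenylated at C2 and the selenoxide eliminates syn towards C3 (the only β‑hydrogens); the C4 centre is untouched (the descriptor changes from R to S by CIP priority only).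

**Step 7**
Reactants: 13 1,3‑dimethoxybenzene
Product: 14 2‑(3,5‑dimethoxyphenyl)‑4,4,5,5‑tetramethyl‑1,3,2‑dioxaborolane
Conditions: [Ir(OMe)(cod)]2 (1 mol %), dtbpy (2 mol %), B2pin2 (0.55 equiv), THF, 80 °C
Reagents that add atoms: bis(pinacolato)diboron, CC1(C)OB(OC1(C)C)B1OC(C)(C)C(C)(C)O1
Why: Sterically controlled Ir‑catalysed C–H borylation takes the only C–H bond that is not ortho to a methoxy group (C5).

**Step 8**
Reactants: 12 (4S)‑4‑(3,4‑dimethoxyphenyl)‑2‑[(2E)‑3‑(3,4‑dimethoxyphenyl)prop‑2‑enoyl]cyclopent‑2‑en‑1‑one; 14 2‑(3,5‑dimethoxyphenyl)‑4,4,5,5‑tetramethyl‑1,3,2‑dioxaborolane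
Product: 15 (2S,3R,4S)‑4‑(3,4‑dimethoxyphenyl)‑3‑(3,5‑dimethoxyphenyl)‑2‑[(2E)‑3‑(3,4‑dimethoxyphenyl)prop‑2‑enoyl]cyclopentan‑1‑one
Conditions: [Rh(cod)OH]2 (3 mol %), dioxane–H2O 10:1, 30 °C, no added base
Reagents that add atoms: none
Why: Rh‑catalysed conjugate addition (Hayashi–Miyaura type) to the doubly activated ring alkene, which is far more electrophilic than the cinnamoyl alkene; the aryl group enters at C3 anti to the C4 aryl group (substrate control) and the β‑diketone centre C2 settles trans (thermodynamic).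

**Step 9**
Reactants: 15 (2S,3R,4S)‑4‑(3,4‑dimethoxyphenyl)‑3‑(3,5‑dimethoxyphenyl)‑2‑[(2E)‑3‑(3,4‑dimethoxyphenyl)prop‑2‑enoyl]cyclopentan‑1‑one; 16 N‑methoxy‑N‑methylacetamide
Product: 19 (1S,5R,6R,7R)‑7‑(3,4‑dimethoxyphenyl)‑6‑(3,5‑dimethoxyphenyl)‑4‑[(E)‑2‑(3,4‑dimethoxyphenyl)ethenyl]bicyclo[3.2.1]oct‑3‑ene‑2,8‑dione, via triketone 17 (not isolated), via bridged aldol 18 (not isolated)
Conditions: LDA (3.2 equiv), THF, −78 to −30 °C; 16 (1.3 equiv), −78 to 0 °C; then AcOH (3.5 equiv), 45 °C (no alkoxide or hydroxide)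
Reagents that add atoms: none
Why: Hauser–Harris C‑acylation of the β‑diketone dianion at the free α′‑CH2 gives triketone 17, whose two freely epimerising acyl‑bearing centres close by a Collie–Harris (Robinson‑type) intramolecular aldol condensation of the acetyl CH3 onto the cinnamoyl C=O on the ring face anti to the 3,5‑dimethoxyphenyl group (the bulky new carbinol carbon avoids a cis aryl neighbour), and this fixes both bridgeheads as in the target.

**Step 10**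
Reactants: 19 (1S,5R,6R,7R)‑7‑(3,4‑dimethoxyphenyl)‑6‑(3,5‑dimethoxyphenyl)‑4‑[(E)‑2‑(3,4‑dimethoxyphenyl)ethenyl]bicyclo[3.2.1]oct‑3‑ene‑2,8‑dione
Product: 20 jezonodione, (1S,5R,6R,7R)‑7‑(3,4‑dihydroxyphenyl)‑6‑(3,5‑dihydroxyphenyl)‑4‑[(E)‑2‑(3,4‑dihydroxyphenyl)ethenyl]bicyclo[3.2.1]oct‑3‑ene‑2,8‑dione
Conditions: BBr3 (10 equiv), CH2Cl2, −78 to 0 °C; quench MeOH/H2O at −78 °C, NaHCO3 to pH 6–7
Reagents that add atoms: none
Why: Lewis‑acid cleavage of the six aryl methyl ethers; BBr3 bound to the ether oxygens deactivates the aryl rings against ionisation of the benzylic C1–C7 bond, and no stereocentre is touched.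

**Compound list**
1 | veratrole (1,2‑dimethoxybenzene) | COc1ccccc1OC | starting material
2 | 4‑bromo‑1,2‑dimethoxybenzene | COc1ccc(Br)cc1OC | intermediate
3 | 3‑oxocyclobutane‑1‑carboxylic acid | O=C1CC(C1)C(=O)O | starting material
4 | 3‑(3,4‑dimethoxyphenyl)cyclobutan‑1‑one | O=C1CC(C1)c1ccc(OC)c(OC)c1 | intermediate
5 | but‑3‑en‑2‑one (methyl vinyl ketone) | CC(=O)C=C | starting material
6 | (3E)‑4‑(3,4‑dimethoxyphenyl)but‑3‑en‑2‑one | CC(=O)/C=C/c1ccc(OC)c(OC)c1 | intermediate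
7 | (5E)‑6‑(3,4‑dimethoxyphenyl)‑1,1,1‑trifluorohex‑5‑ene‑2,4‑dione | O=C(CC(=O)C(F)(F)F)/C=C/c1ccc(OC)c(OC)c1 | intermediate
8 | (3E)‑1‑diazo‑4‑(3,4‑dimethoxyphenyl)but‑3‑en‑2‑one | [N-]=[N+]=CC(=O)/C=C/c1ccc(OC)c(OC)c1 | intermediate
9 | diazonium betaine (Sc‑bound alkoxide; O cis to aryl, N2+ anti to the migrating CH2) | [O-][C@]1(C[C@@H](c2ccc(OC)c(OC)c2)C1)[C@@H]([N+]#N)C(=O)/C=C/c1ccc(OC)c(OC)c1 | intermediate
10 | (4R)‑4‑(3,4‑dimethoxyphenyl)‑2‑[(2E)‑3‑(3,4‑dimethoxyphenyl)prop‑2‑enoyl]cyclopentan‑1‑one (C2 labile, enolised) | O=C1C[C@H](c2ccc(OC)c(OC)c2)CC1C(=O)/C=C/c1ccc(OC)c(OC)c1 | intermediate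
11 | (4S)‑4‑(3,4‑dimethoxyphenyl)‑2‑[(2E)‑3‑(3,4‑dimethoxyphenyl)prop‑2‑enoyl]‑2‑(phenylselanyl)cyclopentan‑1‑one (C2 epimers) | O=C1C[C@H](c2ccc(OC)c(OC)c2)CC1([Se]c1ccccc1)C(=O)/C=C/c1ccc(OC)c(OC)c1 | intermediate
12 | (4S)‑4‑(3,4‑dimethoxyphenyl)‑2‑[(2E)‑3‑(3,4‑dimethoxyphenyl)prop‑2‑enoyl]cyclopent‑2‑en‑1‑one | O=C1C[C@H](c2ccc(OC)c(OC)c2)C=C1C(=O)/C=C/c1ccc(OC)c(OC)c1 | intermediate
13 | 1,3‑dimethoxybenzene | COc1cccc(OC)c1 | starting material
14 | 2‑(3,5‑dimethoxyphenyl)‑4,4,5,5‑tetramethyl‑1,3,2‑dioxaborolane | COc1cc(OC)cc(c1)B1OC(C)(C)C(C)(C)O1 | intermediate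
15 | (2S,3R,4S)‑4‑(3,4‑dimethoxyphenyl)‑3‑(3,5‑dimethoxyphenyl)‑2‑[(2E)‑3‑(3,4‑dimethoxyphenyl)prop‑2‑enoyl]cyclopentan‑1‑one | O=C1C[C@H](c2ccc(OC)c(OC)c2)[C@@H](c2cc(OC)cc(OC)c2)[C@@H]1C(=O)/C=C/c1ccc(OC)c(OC)c1 | intermediate
16 | N‑methoxy‑N‑methylacetamide | CC(=O)N(C)OC | starting material
17 | (2S,3R,4R,5R)‑2‑acetyl‑3‑(3,4‑dimethoxyphenyl)‑4‑(3,5‑dimethoxyphenyl)‑5‑[(2E)‑3‑(3,4‑dimethoxyphenyl)prop‑2‑enoyl]cyclopentan‑1‑one (C2/C5 labile; the cis‑diacyl epimer that cyclises is drawn) | CC(=O)[C@@H]1[C@H](c2ccc(OC)c(OC)c2)[C@@H](c2cc(OC)cc(OC)c2)[C@H](C(=O)/C=C/c2ccc(OC)c(OC)c2)C1=O | intermediate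
18 | (1S,5R,6R,7R)‑7‑(3,4‑dimethoxyphenyl)‑6‑(3,5‑dimethoxyphenyl)‑4‑[(E)‑2‑(3,4‑dimethoxyphenyl)ethenyl]‑4‑hydroxybicyclo[3.2.1]octane‑2,8‑dione (C4 epimers) | O=C1CC(O)(/C=C/c2ccc(OC)c(OC)c2)[C@@H]2C(=O)[C@H]1[C@H](c1ccc(OC)c(OC)c1)[C@H]2c1cc(OC)cc(OC)c1 | intermediate
19 | (1S,5R,6R,7R)‑7‑(3,4‑dimethoxyphenyl)‑6‑(3,5‑dimethoxyphenyl)‑4‑[(E)‑2‑(3,4‑dimethoxyphenyl)ethenyl]bicyclo[3.2.1]oct‑3‑ene‑2,8‑dione | O=C1C=C(/C=C/c2ccc(OC)c(OC)c2)[C@@H]2C(=O)[C@H]1[C@H](c1ccc(OC)c(OC)c1)[C@H]2c1cc(OC)cc(OC)c1 | intermediate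
20 | jezonodione | O=C1C=C(/C=C/c2ccc(O)c(O)c2)[C@@H]2C(=O)[C@H]1[C@H](c1ccc(O)c(O)c1)[C@H]2c1cc(O)cc(O)c1 | target

**Totals**
Total steps: 10. Longest linear sequence: 8 (steps 1, 3, 4, 5, 6, 8, 9, 10).

**Three steps most likely to fail, and fallbacks**

Step 5 (the new desymmetrising ring expansion). The acceptor‑type vinyl diazoketone may be too weak a nucleophile, the β‑diketone product may hold on to Sc(III), and the enantioselectivity is untested. The fallback uses known chemistry and sets out from 4 and 8: BF3·OEt2 (1.1 equiv) in CH2Cl2 at −78 °C, the established Lewis‑acid‑promoted homologation of cyclobutanones with α‑diazo carbonyl compounds, gives racemic 4‑(3,4‑dimethoxyphenyl)‑2‑[(2E)‑3‑(3,4‑dimethoxyphenyl)prop‑2‑enoyl]cyclopentan‑1‑one F1. Preparative chiral SFC then gives the (4R) enantiomer, which is 10, and the route goes on at step 6.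

Step 9 (one‑pot acylation and bridged aldol condensation). The acetyl CH3 is the least acidic site of triketone 17, so the aldol may be slow, and the facial preference (about 3:1 or better expected) is argued, not proven. The fallback replaces the aldol by an olefination and sets out from 15. The same dianion is acylated with 2‑chloro‑N‑methoxy‑N‑methylacetamide to give the chloroacetyl triketone F2. PPh3 in MeCN gives the phosphonium chloride F3. Aqueous NaHCO3/CH2Cl2 gives the stabilised acyl ylide F4; this forms selectively because the phosphonium CH2 is more acidic than the β‑diketone units. Heating in toluene at 90 °C closes the ring by intramolecular Wittig reaction with the cinnamoyl C=O and comes back to the route at 19.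

Step 10 (global demethylation). Bicyclo[3.2.1]octenediones with a para‑oxygenated aryl group at C7 are known to rearrange under acid to dihydrobenzofurans by C1–C7 ionisation, and BBr3 or the HBr formed on work‑up may trigger this. The fallback moves the demethylation to a robust stage and changes the protecting group; it sets out from 15. BBr3 (CH2Cl2, −78 to 0 °C) on 15 gives the hexaphenol F5. TBSCl/imidazole in DMF gives the hexakis(TBS) ether F6. The step‑9 protocol (LDA; 16; AcOH, 45 °C) then passes through the silylated triketone F7 and the silylated bridged aldol F8 (neither isolated) to the hexakis(TBS) ether of jezonodione F9. TBAF buffered with AcOH in THF at 0 °C removes the silyl groups under near‑neutral conditions and comes back to the route at 20.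

**Further compounds**
F1 | step 5 | racemic 4‑(3,4‑dimethoxyphenyl)‑2‑[(2E)‑3‑(3,4‑dimethoxyphenyl)prop‑2‑enoyl]cyclopentan‑1‑one | O=C1CC(c2ccc(OC)c(OC)c2)CC1C(=O)/C=C/c1ccc(OC)c(OC)c1
F2 | step 9 | (3R,4R)‑2‑(chloroacetyl)‑3‑(3,4‑dimethoxyphenyl)‑4‑(3,5‑dimethoxyphenyl)‑5‑[(2E)‑3‑(3,4‑dimethoxyphenyl)prop‑2‑enoyl]cyclopentan‑1‑one (C2/C5 labile) | ClCC(=O)[C@@H]1[C@H](c2ccc(OC)c(OC)c2)[C@@H](c2cc(OC)cc(OC)c2)[C@H](C(=O)/C=C/c2ccc(OC)c(OC)c2)C1=O
F3 | step 9 | phosphonium chloride from F2 and PPh3 | [Cl-].O=C(C[P+](c1ccccc1)(c1ccccc1)c1ccccc1)[C@@H]1[C@H](c2ccc(OC)c(OC)c2)[C@@H](c2cc(OC)cc(OC)c2)[C@H](C(=O)/C=C/c2ccc(OC)c(OC)c2)C1=O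
F4 | step 9 | acyl(triphenylphosphoranylidene)methyl ylide from F3 | O=C(C=P(c1ccccc1)(c1ccccc1)c1ccccc1)[C@@H]1[C@H](c2ccc(OC)c(OC)c2)[C@@H](c2cc(OC)cc(OC)c2)[C@H](C(=O)/C=C/c2ccc(OC)c(OC)c2)C1=O
F5 | step 10 | (2S,3R,4S)‑4‑(3,4‑dihydroxyphenyl)‑3‑(3,5‑dihydroxyphenyl)‑2‑[(2E)‑3‑(3,4‑dihydroxyphenyl)prop‑2‑enoyl]cyclopentan‑1‑one | O=C1C[C@H](c2ccc(O)c(O)c2)[C@@H](c2cc(O)cc(O)c2)[C@@H]1C(=O)/C=C/c1ccc(O)c(O)c1
F6 | step 10 | hexakis(tert‑butyldimethylsilyl) ether of F5 | O=C1C[C@H](c2ccc(O[Si](C)(C)C(C)(C)C)c(O[Si](C)(C)C(C)(C)C)c2)[C@@H](c2cc(O[Si](C)(C)C(C)(C)C)cc(O[Si](C)(C)C(C)(C)C)c2)[C@@H]1C(=O)/C=C/c1ccc(O[Si](C)(C)C(C)(C)C)c(O[Si](C)(C)C(C)(C)C)c1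
F7 | step 10 | hexakis(tert‑butyldimethylsilyl) analogue of triketone 17 | CC(=O)[C@@H]1[C@H](c2ccc(O[Si](C)(C)C(C)(C)C)c(O[Si](C)(C)C(C)(C)C)c2)[C@@H](c2cc(O[Si](C)(C)C(C)(C)C)cc(O[Si](C)(C)C(C)(C)C)c2)[C@H](C(=O)/C=C/c2ccc(O[Si](C)(C)C(C)(C)C)c(O[Si](C)(C)C(C)(C)C)c2)C1=O
F8 | step 10 | hexakis(tert‑butyldimethylsilyl) analogue of bridged aldol 18 | O=C1CC(O)(/C=C/c2ccc(O[Si](C)(C)C(C)(C)C)c(O[Si](C)(C)C(C)(C)C)c2)[C@@H]2C(=O)[C@H]1[C@H](c1ccc(O[Si](C)(C)C(C)(C)C)c(O[Si](C)(C)C(C)(C)C)c1)[C@H]2c1cc(O[Si](C)(C)C(C)(C)C)cc(O[Si](C)(C)C(C)(C)C)c1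
F9 | step 10 | hexakis(tert‑butyldimethylsilyl) ether of jezonodione | O=C1C=C(/C=C/c2ccc(O[Si](C)(C)C(C)(C)C)c(O[Si](C)(C)C(C)(C)C)c2)[C@@H]2C(=O)[C@H]1[C@H](c1ccc(O[Si](C)(C)C(C)(C)C)c(O[Si](C)(C)C(C)(C)C)c1)[C@H]2c1cc(O[Si](C)(C)C(C)(C)C)cc(O[Si](C)(C)C(C)(C)C)c1
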